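**Plan**

- Retrosynthesis: the four O–S bonds are cut first (back to quercetin), then the five O–benzyl bonds, then C5–O and C7–O (back to C–F). Ring C is then opened at C3–C4 and O1–C8a, and the B-ring ketone is cut last at C2–C1'.
- Enabling feature: the oxygen-bearing carbons of ring A (C5, C7, C8a) lie ortho, para and ortho to C4a, the carbon that holds the C4 carbonyl. A 2,4,6-trifluorobenzoyl group can therefore supply ring A together with C4: each fluorine marks a future C–O bond and each is activated for displacement by that carbonyl.
- Forward: rings A and B are bought as arenes. C2–C1' is made by Grignard addition to a Weinreb amide. Ring C, the only ring built, closes in step 3 by enolate C-acylation (C3–C4) and fluoride displacement (O1–C8a). The two remaining fluorides are then exchanged for benzyloxy groups, all benzyl ethers are removed, and the four unchelated hydroxyls are sulfated.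
- Stereochemistry: the target has no stereocentre and no stereogenic double bond, so nothing has to be controlled.

Key step: step 3

Assumption: the target is taken as drawn, as the free tetrakis(hydrogen sulfate); it is released from its ammonium salt by cold proton exchange in the last step and would be kept cold, or neutralised for storage.

**Route**

Step 1
Reactants: 1 benzyloxyacetyl chloride
Product: 2 2-(benzyloxy)-N-methoxy-N-methylacetamide
Conditions: MeNH(OMe)·HCl, K2CO3, H2O/CH2Cl2, 0 °C → rt
Reagents that add atoms: N,O-dimethylhydroxylamine hydrochloride, SMILES CNOC.Cl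
Why: Schotten–Baumann N-acylation, in which the acid chloride reacts with the liberated hydroxylamine much faster than with water while aqueous K2CO3 takes up both equivalents of HCl and the benzyl ether is untouched.

Step 2
Reactants: 3 4-bromo-1,2-bis(benzyloxy)benzene; 2 2-(benzyloxy)-N-methoxy-N-methylacetamide
Product: 6 2-(benzyloxy)-1-[3,4-bis(benzyloxy)phenyl]ethanone, via aryl Grignard reagent 4 (not isolated), via chelated tetrahedral adduct 5 (not isolated)
Conditions: Mg turnings (iodine crystal), THF, 45 °C; then 2, THF, 0 °C → rt; 1 M HCl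
Reagents that add atoms: none
Why: Weinreb ketone synthesis, in which magnesium insertion gives the aryl Grignard reagent and its single addition to the amide is held as the N-methoxy chelate 5 until the acidic quench, so that no tertiary alcohol can form.

Step 3
Reactants: 6 2-(benzyloxy)-1-[3,4-bis(benzyloxy)phenyl]ethanone; 7 2,4,6-trifluorobenzoyl chloride
Product: 10 3-(benzyloxy)-2-[3,4-bis(benzyloxy)phenyl]-5,7-difluorochromen-4-one, via lithium enolate 8 (not isolated), via trifluorophenyl 1,3-diketone 9 (not isolated)
Conditions: LiN(SiMe3)2 (2.2 equiv), THF, −78 °C; 7, −78 → 0 °C; aq NH4Cl work-up; crude 9, K2CO3, DMF, 70 °C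
Reagents that add atoms: none
Why: LiN(SiMe3)2 deprotonates the CH2 of 6, acidified by the carbonyl and chelated through the benzyloxy oxygen, to give the Z-enolate 8, whose carbon attacks acid chloride 7 (Claisen-type C-acylation, C3–C4), and the second equivalent of base at once deprotonates the new diketone 9 so that it is withdrawn as its chelated diketonate. After work-up, K2CO3 in DMF regenerates the enolate of 9, whose oxygen on the ring B side adds to an ortho C–F carbon to give a Meisenheimer complex stabilised by the C4 carbonyl and the two remaining fluorines, and loss of fluoride forms O1–C8a. The closest known chemistry is the flavone synthesis from aryl ketone enolates and 2-fluorobenzoyl chlorides, together with the cyclisation of 2-halobenzoyl 1,3-dicarbonyl compounds to chromones and quinolones. Ring C closes as a six-membered ring by intramolecular nucleophilic aromatic substitution (addition–elimination), formally a 6-endo-trig attack at C8a of the C4a=C8a–C4=O unit. No stereocentre is formed, because C3 of 9 becomes sp2 in 10. The step needs C- over O-acylation, which the lithium counter-ion in THF, the excess base and the stability of the diketonate should secure (an enol ester can pass its acyl group to remaining enolate), and it needs one defined fluoride to leave, which holds because the two ortho fluorides are equivalent by symmetry and the para one is beyond the reach of the enolate oxygen.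

Step 4
Reactants: 10 3-(benzyloxy)-2-[3,4-bis(benzyloxy)phenyl]-5,7-difluorochromen-4-one
Product: 11 3,5,7-tris(benzyloxy)-2-[3,4-bis(benzyloxy)phenyl]chromen-4-one
Conditions: BnOH (3 equiv), NaH (3 equiv), THF, 0 °C; then 10, DMF, rt → 60 °C
Reagents that add atoms: benzyl alcohol, SMILES OCc1ccccc1
Why: Twofold nucleophilic aromatic substitution (addition–elimination), feasible because the 5- and 7-fluorides are ortho and para to the carbonyl-bearing C4a and meta to each other, so the first benzyloxy group does not sit on a charge-bearing carbon of the second Meisenheimer complex.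

Step 5
Reactants: 11 3,5,7-tris(benzyloxy)-2-[3,4-bis(benzyloxy)phenyl]chromen-4-one
Product: 12 quercetin, 2-(3,4-dihydroxyphenyl)-3,5,7-trihydroxychromen-4-one
Conditions: H2 (1 atm), 10% Pd/C, THF/MeOH, rt
Reagents that add atoms: none
Why: Catalytic hydrogenolysis should cleave all five benzylic C–O bonds to toluene, while the tetrasubstituted, cross-conjugated C2=C3 bond of the flavonol is not expected to be reduced at balloon pressure.

Step 6
Reactants: 12 quercetin
Product: 13 quercetin 3,7,3',4'-tetra-O-sulfate, the tetrakis(hydrogen sulfate) with free 5-hydroxyl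
Conditions: SO3·NEt3 (16 equiv), DMA, 65 °C; Sephadex LH-20; Dowex 50WX8 (H+ form), H2O, 0 °C; lyophilise
Reagents that add atoms: sulfur trioxide–triethylamine complex, SMILES CC[N+](CC)(CC)S(=O)(=O)[O-]
Why: O-Sulfonation of phenolic and enolic hydroxyls by an amine–SO3 complex should take the 3-, 7-, 3'- and 4'-hydroxyls, whereas the 5-hydroxyl is held in a six-membered hydrogen bond to the C4 carbonyl and is expected to stay free at this temperature, and cold proton exchange then gives the free acid.

**Compound list**

1 | benzyloxyacetyl chloride | O=C(Cl)COCc1ccccc1 | starting material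
2 | 2-(benzyloxy)-N-methoxy-N-methylacetamide | CON(C)C(=O)COCc1ccccc1 | intermediate
3 | 4-bromo-1,2-bis(benzyloxy)benzene | Brc1ccc(OCc2ccccc2)c(OCc2ccccc2)c1 | starting material
4 | [3,4-bis(benzyloxy)phenyl]magnesium bromide (formed in the flask) | Br[Mg]c1ccc(OCc2ccccc2)c(OCc2ccccc2)c1 | intermediate
5 | bromomagnesium 2-(benzyloxy)-1-[3,4-bis(benzyloxy)phenyl]-1-[methoxy(methyl)amino]ethanolate, racemic chelate (formed in the flask) | CON(C)C(COCc1ccccc1)(O[Mg]Br)c1ccc(OCc2ccccc2)c(OCc2ccccc2)c1 | intermediate
6 | 2-(benzyloxy)-1-[3,4-bis(benzyloxy)phenyl]ethanone | O=C(COCc1ccccc1)c1ccc(OCc2ccccc2)c(OCc2ccccc2)c1 | intermediate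
7 | 2,4,6-trifluorobenzoyl chloride | O=C(Cl)c1c(F)cc(F)cc1F | starting material
8 | lithium (Z)-2-(benzyloxy)-1-[3,4-bis(benzyloxy)phenyl]ethen-1-olate (formed in the flask) | [Li]O/C(=C\OCc1ccccc1)c1ccc(OCc2ccccc2)c(OCc2ccccc2)c1 | intermediate
9 | 2-(benzyloxy)-1-[3,4-bis(benzyloxy)phenyl]-3-(2,4,6-trifluorophenyl)propane-1,3-dione, racemic and enolisable (carried on crude) | O=C(c1ccc(OCc2ccccc2)c(OCc2ccccc2)c1)C(OCc1ccccc1)C(=O)c1c(F)cc(F)cc1F | intermediate
10 | 3-(benzyloxy)-2-[3,4-bis(benzyloxy)phenyl]-5,7-difluorochromen-4-one | O=c1c(OCc2ccccc2)c(-c2ccc(OCc3ccccc3)c(OCc3ccccc3)c2)oc2cc(F)cc(F)c12 | intermediate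
11 | 3,5,7-tris(benzyloxy)-2-[3,4-bis(benzyloxy)phenyl]chromen-4-one | O=c1c(OCc2ccccc2)c(-c2ccc(OCc3ccccc3)c(OCc3ccccc3)c2)oc2cc(OCc3ccccc3)cc(OCc3ccccc3)c12 | intermediate
12 | quercetin, 2-(3,4-dihydroxyphenyl)-3,5,7-trihydroxychromen-4-one | O=c1c(O)c(-c2ccc(O)c(O)c2)oc2cc(O)cc(O)c12 | intermediate
13 | quercetin 3,7,3',4'-tetra-O-sulfate | O=c1c(OS(=O)(=O)O)c(-c2ccc(OS(=O)(=O)O)c(OS(=O)(=O)O)c2)oc2cc(OS(=O)(=O)O)cc(O)c12 | target

**Step count and risks**

Total step count: 6. Longest linear sequence: 6 steps (1 → 2 → 6 → 10 → 11 → 12 → 13).

Steps most likely to fail: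

1. Step 3. The enolate may be acylated on oxygen, or the excess amide base may consume the acid chloride, so that too little diketonate reaches the cyclisation. Fallback: setting out from 6, the lithium enolate would be added to 2,4,6-trifluorobenzaldehyde (LiN(SiMe3)2, THF, −78 °C). This aldol addition can only form the C–C bond and would give 2-(benzyloxy)-1-[3,4-bis(benzyloxy)phenyl]-3-hydroxy-3-(2,4,6-trifluorophenyl)propan-1-one F1 as a mixture of racemic diastereomers. Oxidation with Dess–Martin periodinane (NaHCO3, CH2Cl2) would give the diketone 9, now isolated, and K2CO3 in DMF at 70 °C would close ring C, coming back to the route at 10.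

2. Step 4. The second fluoride displacement may stall, or benzyloxide may add at C2 and open the pyranone ring, which then fragments. Fallback: setting out from 10, NaOMe in MeOH/THF at reflux would be used; it is a smaller nucleophile, and its addition at C2 is reversible in methanol. This would give 3-(benzyloxy)-2-[3,4-bis(benzyloxy)phenyl]-5,7-dimethoxychromen-4-one F2. Hydrogenolysis (H2, 10% Pd/C, THF/MeOH) would remove the three benzyl groups to give 2-(3,4-dihydroxyphenyl)-3-hydroxy-5,7-dimethoxychromen-4-one F3. BBr3 (CH2Cl2, −78 °C → rt) would then cleave both methyl ethers, coming back to the route at 12.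

3. Step 6. Sulfation may stop at tri-sulfates that cannot be separated from the tetra-sulfate as salts, may run on to the 5-hydroxyl, or sulfate esters may hydrolyse during the proton exchange. Fallback: setting out from 12, 2,2,2-trichloroethyl chlorosulfate (Et3N, DMAP, THF, 0 °C → rt) would be used, giving the neutral quercetin 3,7,3',4'-tetrakis(2,2,2-trichloroethyl sulfate) F4 with the chelated 5-hydroxyl untouched; it can be purified on silica gel. Reductive removal of the four trichloroethyl groups (Zn dust, HCO2NH4, MeOH, rt) and the same cold proton exchange would then come back to the route at 13.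

**Further compounds**

F1 | step 3 | 2-(benzyloxy)-1-[3,4-bis(benzyloxy)phenyl]-3-hydroxy-3-(2,4,6-trifluorophenyl)propan-1-one (mixture of racemic diastereomers) | O=C(c1ccc(OCc2ccccc2)c(OCc2ccccc2)c1)C(OCc1ccccc1)C(O)c1c(F)cc(F)cc1F
F2 | step 4 | 3-(benzyloxy)-2-[3,4-bis(benzyloxy)phenyl]-5,7-dimethoxychromen-4-one | O=c1c(OCc2ccccc2)c(-c2ccc(OCc3ccccc3)c(OCc3ccccc3)c2)oc2cc(OC)cc(OC)c12
F3 | step 4 | 2-(3,4-dihydroxyphenyl)-3-hydroxy-5,7-dimethoxychromen-4-one | O=c1c(O)c(-c2ccc(O)c(O)c2)oc2cc(OC)cc(OC)c12
F4 | step 6 | quercetin 3,7,3',4'-tetrakis(2,2,2-trichloroethyl sulfate) | O=c1c(OS(=O)(=O)OCC(Cl)(Cl)Cl)c(-c2ccc(OS(=O)(=O)OCC(Cl)(Cl)Cl)c(OS(=O)(=O)OCC(Cl)(Cl)Cl)c2)oc2cc(OS(=O)(=O)OCC(Cl)(Cl)Cl)cc(O)c12
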